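**Retrosynthetic overview**

1. The strategy rests on one feature of ring A (the ten-membered carbocycle C1–C10): C6 is a carbinol carbon bonded to C5 of the E C4=C5 alkene, and the C15 methyl on C4 is cis to C6. This is the imprint of a syn addition of an aldehyde carbon and a methyl group across a terminal alkyne C4≡C5, so C5–C6 and C4–C15 are cut together and ring A is closed first, by a nickel/ZnMe2 alkylative coupling of an ynal.
2. Ring B (the α-methylene-γ-lactone O6–C12–C11–C7–C6) is closed second, by oxidative lactonisation of the C6/C12 diol; the epoxy ester on O8 is attached last.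
3. The ynal is built from 2,3-O-isopropylidene-D-ribono-1,4-lactone (sugar C1–C5 become C7, C8, C9, C10, C14): Z-selective Wittig at C10, acylation of a 2-lithioallyl silyl ether at C7, then chelation-controlled hydroxymethylation, which brings in C6 and sets C7.
4. The (2S,3R)-epoxy acid comes from tiglic acid by Sharpless asymmetric epoxidation.

Key step: step 13

Remark: germacrane numbering is used for the target and all intermediates (ring A carbons C1–C10, C11–C13 of the methylene lactone, C14 on C10, C15 on C4, On = oxygen on Cn); the epoxy acid of step 20 is assumed to be used at once, without storage.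

**Step 1**
Reactants: 1 2,3-O-isopropylidene-D-ribono-1,4-lactone
Product: 2 5-deoxy-5-iodo-2,3-O-isopropylidene-D-ribono-1,4-lactone
Conditions: I2, PPh3, imidazole, toluene, 70 °C
Reagents that add atoms: iodine, II
Why: Appel-type (Garegg–Samuelsson) iodination of the only free, primary hydroxyl; the lactone, the acetonide and all stereocentres are untouched.

**Step 2**
Reactants: 2 5-deoxy-5-iodo-2,3-O-isopropylidene-D-ribono-1,4-lactone
Product: 3 5-deoxy-2,3-O-isopropylidene-D-ribono-1,4-lactone
Conditions: H2 (1 atm), 10% Pd/C, Et3N, EtOAc, rt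
Reagents that add atoms: none
Why: Catalytic hydrogenolysis of the primary C–I bond with Et3N as acid scavenger; the cis-dioxolane now carries the C8 and C9 configuration of the target and the C4–CH3 unit is the future C10–C14.

**Step 3**
Reactants: 3 5-deoxy-2,3-O-isopropylidene-D-ribono-1,4-lactone
Product: 4 (4R,5R)-5-[(1R)-1-hydroxyethyl]-N-methoxy-N,2,2-trimethyl-1,3-dioxolane-4-carboxamide
Conditions: MeNH(OMe)·HCl, AlMe3, CH2Cl2, 0 °C to rt
Reagents that add atoms: N,O-dimethylhydroxylamine hydrochloride, CNOC.Cl
Why: Weinreb amide formation by aminolysis of the γ-lactone with the AlMe3-derived aluminium amide, which does not epimerise the α-alkoxy centre; the crude γ-hydroxy amide is oxidised at once because it can relactonise.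

**Step 4**
Reactants: 4 γ-hydroxy Weinreb amide
Product: 5 (4R,5S)-5-acetyl-N-methoxy-N,2,2-trimethyl-1,3-dioxolane-4-carboxamide
Conditions: Dess–Martin periodinane, NaHCO3, CH2Cl2, 0 °C to rt
Reagents that add atoms: none
Why: Dess–Martin oxidation of the secondary alcohol under buffered conditions gives the C10 methyl ketone without epimerising the cis-dioxolane (the descriptor at the ketone-bearing carbon changes only because the priorities change).

**Step 5**
Reactants: 6 5-(trimethylsilyl)pent-4-yn-1-ol
Product: 7 (5-iodopent-1-yn-1-yl)trimethylsilane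
Conditions: I2, PPh3, imidazole, CH2Cl2, 0 °C to rt
Reagents that add atoms: iodine, II
Why: Appel-type iodination of the primary alcohol; the silylated alkyne is inert.

**Step 6**
Reactants: 7 (5-iodopent-1-yn-1-yl)trimethylsilane
Product: 8 triphenyl[5-(trimethylsilyl)pent-4-yn-1-yl]phosphonium iodide
Conditions: PPh3, MeCN, reflux
Reagents that add atoms: triphenylphosphine, c1ccc(cc1)P(c1ccccc1)c1ccccc1
Why: SN2 quaternisation of PPh3 by the primary iodide.

**Step 7**
Reactants: 8 phosphonium iodide; 5 keto Weinreb amide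
Product: 10 (4R,5R)-N-methoxy-N,2,2-trimethyl-5-[(2Z)-7-(trimethylsilyl)hept-2-en-6-yn-2-yl]-1,3-dioxolane-4-carboxamide, via phosphonium ylide 9 (not isolated)
Conditions: NaN(SiMe3)2, THF, −78 °C; then 5, −78 °C to rt
Reagents that add atoms: none
Why: Wittig olefination of an α-alkoxy methyl ketone with a non-stabilised ylide, a reaction type known to give the trisubstituted alkene with the new chain cis to the alkoxy-bearing carbon (here 1(10)Z, C2 cis to C9); the Weinreb amide does not react with the ylide at low temperature and the alkyne stays masked as its TMS derivative.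

**Step 8**
Reactants: 11 2-bromoprop-2-en-1-ol
Product: 12 [(2-bromoprop-2-en-1-yl)oxy](tert-butyl)dimethylsilane
Conditions: TBSCl, imidazole, CH2Cl2, rt
Reagents that add atoms: tert-butyldimethylsilyl chloride, CC(C)(C)[Si](C)(C)Cl
Why: Standard silylation of a primary allylic alcohol.

**Step 9**
Reactants: 12 2-bromoallyl TBS ether; 10 Z-alkenyl Weinreb amide
Product: 14 2-{[(tert-butyldimethylsilyl)oxy]methyl}-1-{(4R,5R)-2,2-dimethyl-5-[(2Z)-7-(trimethylsilyl)hept-2-en-6-yn-2-yl]-1,3-dioxolan-4-yl}prop-2-en-1-one, via 2-lithioallyl silyl ether 13 (not isolated)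
Conditions: t-BuLi (2 equiv), Et2O, −78 °C; then 10, −78 °C; then H2O
Reagents that add atoms: none
Why: Bromine–lithium exchange gives the vinyllithium (kept at −78 °C so that the silyl group does not migrate to carbon), and its acylation by the Weinreb amide stops at the ketone because the chelated tetrahedral adduct survives until work-up; this places C11–C13 on C7 as the enone.

**Step 10**
Reactants: 14 C7 enone
Product: 16 (2R)-3-{[(tert-butyldimethylsilyl)oxy]methyl}-2-{(4R,5R)-5-[(2Z)-hept-2-en-6-yn-2-yl]-2,2-dimethyl-1,3-dioxolan-4-yl}but-3-ene-1,2-diol (C6 CH2OH and C7 tertiary OH with the target configuration; terminal alkyne), via β-hydroxysilane 15 (not isolated)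
Conditions: (i-PrO)Me2SiCH2MgCl, THF, −78 to −20 °C; then KF, KHCO3, 30% H2O2, THF/MeOH, rt; then K2CO3, MeOH, rt
Reagents that add atoms: (isopropoxydimethylsilyl)methylmagnesium chloride, CC(C)O[Si](C)(C)C[Mg]Cl; hydrogen peroxide, OO
Why: Nucleophilic hydroxymethylation of a ketone (silylmethyl Grignard addition, then Tamao–Fleming oxidation of the C–Si bond): magnesium should bridge the C7 carbonyl and the α-oxygen O8 of the dioxolane (Cram chelate model), so that the CH2 group attacks the face away from C9 and sets C7 with O7 syn to O8 along C9–C8–C7–C6 as in the target, the hard and bulky reagent adding 1,2 to the enone; the fluoride/carbonate/methanol medium of the oxidation also removes the alkynyl TMS group.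

**Step 11**
Reactants: 16 C6,C7-diol
Product: 17 6,7-bis-O-triethylsilyl ether of 16 (primary C6–OTES, tertiary C7–OTES; 8,9-acetonide, C12–OTBS, terminal alkyne)
Conditions: TESOTf (3 equiv), 2,6-lutidine, CH2Cl2, −78 to 0 °C
Reagents that add atoms: triethylsilyl trifluoromethanesulfonate, CC[Si](CC)(CC)OS(=O)(=O)C(F)(F)F
Why: The silyl triflate silylates both the primary and the hindered tertiary hydroxyl, and the ketal, the TBS ether and the alkyne tolerate the lutidine-buffered conditions.

**Step 12**
Reactants: 17 bis-TES ether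
Product: 18 (2S)-3-{[(tert-butyldimethylsilyl)oxy]methyl}-2-{(4R,5R)-5-[(2Z)-hept-2-en-6-yn-2-yl]-2,2-dimethyl-1,3-dioxolan-4-yl}-2-[(triethylsilyl)oxy]but-3-enal (ynal: C6 aldehyde, C7–OTES, same spatial arrangement as in 16)
Conditions: (COCl)2, DMSO, CH2Cl2, −78 to −35 °C; then Et3N, −78 °C to rt
Reagents that add atoms: none
Why: Swern oxidation applied directly to a primary triethylsilyl ether: the activated sulfoxide cleaves and oxidises the primary TES ether while the tertiary TES and the primary TBS ethers survive, which gives the non-enolisable α-silyloxy aldehyde without a free α-hydroxy aldehyde.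

**Step 13**
Reactants: 18 ynal; 19 dimethylzinc
Product: 20 ten-membered allylic alcohol: (1(10)Z,4E)-germacra-1(10),4,11(13)-triene with 6-OH, 7-OTES, 8,9-O-isopropylidene and 12-OTBS (C6–C9 as in the target; C15 methyl on C4 cis to C6)
Conditions: Ni(cod)2 (30 mol%), ZnMe2 (3 equiv), THF, 0 °C, 18 added over 8 h (2 mM final); then H2O
Reagents that add atoms: dimethylzinc (19), C[Zn]C
Why: Proposed new method: the terminal alkyne and the C6 aldehyde of 18 are expected to combine on a zerovalent nickel centre in an oxidative cyclisation to the five-membered metallacycle Ni–O–C6–C5=C4 (nickel on C4), which makes the C5–C6 bond and closes ring A; a methyl group then passes from zinc to nickel and C(sp2)–CH3 reductive elimination puts C15 on C4 on the same side as C6, so the syn addition gives the E C4=C5 alkene directly. The closest known reactions are the nickel-catalysed alkylative coupling of alkynes, aldehydes and organozincs (intermolecular and for five- and six-membered rings) and the nickel-catalysed reductive macrocyclisation of ynals with terminal alkynes to larger rings; a ten-membered carbocycle has not been closed in this way. Ring A closes in an endo mode: the aldehyde carbon bonds to the alkyne terminus C5, both alkyne carbons become ring members and the new alkene is endocyclic. The one new stereocentre, C6, is controlled by the quaternary C7: the non-chelating C7–OSiEt3 bond should lie anti to the forming C5–C6 bond (polar Felkin–Anh arrangement) with the ring carbon C8 gauche to the carbonyl oxygen, which gives O6 anti to O7 along C8–C7–C6–C5 (6R). The step needs regioselectivity (C6 to C5, nickel and then methyl on C4), which the unsubstituted alkyne terminus should secure on steric grounds, and ring closure over oligomerisation, which is helped by the Z C1=C10 alkene and the cis-fused O8/O9 dioxolane that fold the chain and by slow addition at high dilution; uncatalysed methyl transfer from ZnMe2 to the hindered aldehyde is slow at 0 °C.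

**Step 14**
Reactants: 20 ten-membered allylic alcohol
Product: 21 6,7,12-triol (8,9-O-isopropylidene retained)
Conditions: TBAF, THF, 0 °C to rt
Reagents that add atoms: none
Why: Fluoride cleaves the primary TBS and the tertiary TES ether in one operation and leaves the acetonide, so that C6–OH and C12–OH are free for lactonisation while O8 and O9 stay masked.

**Step 15**
Reactants: 21 6,7,12-triol
Product: 24 7-hydroxy-8,9-O-isopropylidene-6,12-olide (α-methylene-γ-lactone trans-fused to ring A), via hydroxy enal 22 (not isolated), via lactol 23 (not isolated)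
Conditions: TEMPO (20 mol%), PhI(OAc)2 (3 equiv), CH2Cl2, rt
Reagents that add atoms: none
Why: TEMPO/PhI(OAc)2 oxidises the primary allylic C12 alcohol in preference to the secondary C6 alcohol, the resulting 2-substituted acrolein is trapped by O6 as the five-membered lactol and this is oxidised on to the α-methylene-γ-butyrolactone (oxidative lactonisation of a 1,4-diol); O8 is still tied up in the acetonide, so only the 6,12-olide can form.

**Step 16**
Reactants: 24 lactone acetonide
Product: 25 7,8,9-trihydroxy-6,12-olide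
Conditions: AcOH/H2O (4:1), rt to 35 °C
Reagents that add atoms: none
Why: Acid-catalysed hydrolysis of the dioxolane; dilute acetic acid is chosen because stronger acid can trigger transannular cyclisation of the 1(10),4-diene, and the non-basic medium avoids migration of the lactone to O8.

**Step 17**
Reactants: 25 triol lactone
Product: 26 9-O-triethylsilyl-7,8-dihydroxy-6,12-olide
Conditions: TESCl (1.1 equiv), imidazole, CH2Cl2/DMF, −40 °C
Reagents that add atoms: chlorotriethylsilane, CC[Si](Cl)(CC)CC
Why: Kinetic mono-silylation under steric control: O9 is a secondary allylic hydroxyl next to an sp2 carbon, whereas O8 is flanked by the fully substituted C7 and O7 is tertiary, so one equivalent of TESCl at low temperature should take O9 only.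

**Step 18**
Reactants: 27 tiglic acid
Product: 28 (E)-2-methylbut-2-en-1-ol
Conditions: LiAlH4, Et2O, 0 °C to rt
Reagents that add atoms: none
Why: Hydride reduction of the carboxylic acid to the allylic alcohol with retention of the alkene geometry.

**Step 19**
Reactants: 28 (E)-2-methylbut-2-en-1-ol
Product: 29 [(2R,3R)-2,3-dimethyloxiran-2-yl]methanol
Conditions: Ti(OiPr)4 (10 mol%), D-(−)-diethyl tartrate (12 mol%), t-BuOOH, 4 Å molecular sieves, CH2Cl2, −20 °C
Reagents that add atoms: tert-butyl hydroperoxide, CC(C)(C)OO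
Why: Sharpless asymmetric epoxidation of the E-allylic alcohol: with the D-(−)-tartrate the oxygen is delivered to the face that gives the (2R,3R)-epoxy alcohol (the L-(+)-tartrate gives 2S,3S), so both epoxide stereocentres are set by the reagent, and the cis relationship of the two methyl groups follows from the E alkene.

**Step 20**
Reactants: 29 (2R,3R)-epoxy alcohol
Product: 31 (2S,3R)-2,3-dimethyloxirane-2-carboxylic acid, via epoxy aldehyde 30 (not isolated)
Conditions: TEMPO (20 mol%), PhI(OAc)2 (2.2 equiv), MeCN/H2O (1:1), 0 °C to rt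
Reagents that add atoms: water, O
Why: TEMPO/PhI(OAc)2 oxidation of a primary alcohol in aqueous acetonitrile, which runs through the aldehyde and its hydrate to the acid under near-neutral conditions that do not open the epoxide; the descriptor at C2 becomes S only because the substituent priorities change.

**Step 21**
Reactants: 31 (2S,3R)-epoxy acid; 26 9-O-TES diol lactone
Product: 33 9-O-triethylsilyl ether of the target (8-O-[(2S,3R)-2,3-dimethyloxirane-2-carbonyl]), via mixed anhydride 32 (not isolated)
Conditions: 2,4,6-trichlorobenzoyl chloride, Et3N, toluene, rt; then 26, DMAP, toluene, rt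
Reagents that add atoms: none
Why: Yamaguchi esterification: the acid is converted into the mixed 2,4,6-trichlorobenzoic anhydride, DMAP transfers the less hindered epoxy acyl group to the only free secondary hydroxyl (O8), the tertiary O7–H does not react, and the epoxide stereocentres are not involved.

**Step 22**
Reactants: 33 9-O-TES ether of the target
Product: 34 CNP0420662.1 (target)
Conditions: HF·pyridine, pyridine, THF, 0 °C
Reagents that add atoms: none
Why: Buffered HF·pyridine removes the secondary allylic TES ether without acyl migration, epoxide opening or attack on the α-methylene lactone.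

**Compound list**

1 | 2,3-O-isopropylidene-D-ribono-1,4-lactone | OC[C@@H]1[C@@H](OC2(C)C)[C@@H](O2)C(=O)O1 | starting material
2 | 5-deoxy-5-iodo-2,3-O-isopropylidene-D-ribono-1,4-lactone | IC[C@@H]1[C@@H](OC2(C)C)[C@@H](O2)C(=O)O1 | intermediate
3 | 5-deoxy-2,3-O-isopropylidene-D-ribono-1,4-lactone | C[C@@H]1[C@@H](OC2(C)C)[C@@H](O2)C(=O)O1 | intermediate
4 | (4R,5R)-5-[(1R)-1-hydroxyethyl]-N-methoxy-N,2,2-trimethyl-1,3-dioxolane-4-carboxamide | C[C@@H](O)[C@@H](OC1(C)C)[C@@H](O1)C(=O)N(C)OC | intermediate
5 | (4R,5S)-5-acetyl-N-methoxy-N,2,2-trimethyl-1,3-dioxolane-4-carboxamide | CC(=O)[C@@H](OC1(C)C)[C@@H](O1)C(=O)N(C)OC | intermediate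
6 | 5-(trimethylsilyl)pent-4-yn-1-ol | C[Si](C)(C)C#CCCCO | starting material
7 | (5-iodopent-1-yn-1-yl)trimethylsilane | C[Si](C)(C)C#CCCCI | intermediate
8 | triphenyl[5-(trimethylsilyl)pent-4-yn-1-yl]phosphonium iodide | C[Si](C)(C)C#CCCC[P+](c1ccccc1)(c1ccccc1)c1ccccc1.[I-] | intermediate
9 | triphenyl[5-(trimethylsilyl)pent-4-yn-1-ylidene]phosphorane (ylide, not isolated) | C[Si](C)(C)C#CCCC=P(c1ccccc1)(c1ccccc1)c1ccccc1 | intermediate
10 | (4R,5R)-N-methoxy-N,2,2-trimethyl-5-[(2Z)-7-(trimethylsilyl)hept-2-en-6-yn-2-yl]-1,3-dioxolane-4-carboxamide | C[Si](C)(C)C#CCC/C=C(/C)[C@@H](OC1(C)C)[C@@H](O1)C(=O)N(C)OC | intermediate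
11 | 2-bromoprop-2-en-1-ol | OCC(Br)=C | starting material
12 | [(2-bromoprop-2-en-1-yl)oxy](tert-butyl)dimethylsilane | C=C(Br)CO[Si](C)(C)C(C)(C)C | intermediate
13 | {3-[(tert-butyldimethylsilyl)oxy]prop-1-en-2-yl}lithium (not isolated) | [Li]C(=C)CO[Si](C)(C)C(C)(C)C | intermediate
14 | 2-{[(tert-butyldimethylsilyl)oxy]methyl}-1-{(4R,5R)-2,2-dimethyl-5-[(2Z)-7-(trimethylsilyl)hept-2-en-6-yn-2-yl]-1,3-dioxolan-4-yl}prop-2-en-1-one (C7 enone) | C[Si](C)(C)C#CCC/C=C(/C)[C@@H](OC1(C)C)[C@@H](O1)C(=O)C(=C)CO[Si](C)(C)C(C)(C)C | intermediate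
15 | C7 tertiary alcohol bearing CH2SiMe2(Oi-Pr) as C6 (β-hydroxysilane, formed as its magnesium alkoxide, not isolated; C7 as in 16) | C[Si](C)(C)C#CCC/C=C(/C)[C@@H](OC1(C)C)[C@@H](O1)[C@](O)(C[Si](C)(C)OC(C)C)C(=C)CO[Si](C)(C)C(C)(C)C | intermediate
16 | (2R)-3-{[(tert-butyldimethylsilyl)oxy]methyl}-2-{(4R,5R)-5-[(2Z)-hept-2-en-6-yn-2-yl]-2,2-dimethyl-1,3-dioxolan-4-yl}but-3-ene-1,2-diol | C#CCC/C=C(/C)[C@@H](OC1(C)C)[C@@H](O1)[C@](O)(CO)C(=C)CO[Si](C)(C)C(C)(C)C | intermediate
17 | 6,7-bis-O-triethylsilyl ether of 16 | C#CCC/C=C(/C)[C@@H](OC1(C)C)[C@@H](O1)[C@](O[Si](CC)(CC)CC)(CO[Si](CC)(CC)CC)C(=C)CO[Si](C)(C)C(C)(C)C | intermediate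
18 | (2S)-3-{[(tert-butyldimethylsilyl)oxy]methyl}-2-{(4R,5R)-5-[(2Z)-hept-2-en-6-yn-2-yl]-2,2-dimethyl-1,3-dioxolan-4-yl}-2-[(triethylsilyl)oxy]but-3-enal (ynal) | C#CCC/C=C(/C)[C@@H](OC1(C)C)[C@@H](O1)[C@](O[Si](CC)(CC)CC)(C=O)C(=C)CO[Si](C)(C)C(C)(C)C | intermediate
19 | dimethylzinc | C[Zn]C | starting material
20 | (1(10)Z,4E)-6-hydroxy-7-(triethylsilyloxy)-8,9-O-isopropylidene-12-(tert-butyldimethylsilyloxy)germacra-1(10),4,11(13)-triene (C6–C9 as in the target) | O[C@@H]1/C=C(\C)CC/C=C(/C)[C@@H](OC2(C)C)[C@@H](O2)[C@]1(C(=C)CO[Si](C)(C)C(C)(C)C)O[Si](CC)(CC)CC | intermediate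
21 | (1(10)Z,4E)-8,9-O-isopropylidene-germacra-1(10),4,11(13)-triene-6,7,12-triol | O[C@@H]1/C=C(\C)CC/C=C(/C)[C@@H](OC2(C)C)[C@@H](O2)[C@]1(C(=C)CO)O | intermediate
22 | 6,7-dihydroxy-8,9-O-isopropylidene-germacra-1(10),4,11(13)-trien-12-al (hydroxy enal, not isolated) | O[C@@H]1/C=C(\C)CC/C=C(/C)[C@@H](OC2(C)C)[C@@H](O2)[C@]1(C(=C)C=O)O | intermediate
23 | 6,12-lactol of 22 (both anomers, not isolated) | C=C1C(O)O[C@@H]2/C=C(\C)CC/C=C(/C)[C@@H](OC3(C)C)[C@@H](O3)[C@@]12O | intermediate
24 | 7-hydroxy-8,9-O-isopropylidene-germacra-1(10)Z,4E,11(13)-trien-6,12-olide | C=C1C(=O)O[C@@H]2/C=C(\C)CC/C=C(/C)[C@@H](OC3(C)C)[C@@H](O3)[C@@]12O | intermediate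
25 | 7,8,9-trihydroxy-germacra-1(10)Z,4E,11(13)-trien-6,12-olide | C=C1C(=O)O[C@@H]2/C=C(\C)CC/C=C(/C)[C@@H](O)[C@@H](O)[C@@]12O | intermediate
26 | 7,8-dihydroxy-9-(triethylsilyloxy)-germacra-1(10)Z,4E,11(13)-trien-6,12-olide | C=C1C(=O)O[C@@H]2/C=C(\C)CC/C=C(/C)[C@@H](O[Si](CC)(CC)CC)[C@@H](O)[C@@]12O | intermediate
27 | tiglic acid, (E)-2-methylbut-2-enoic acid | C/C=C(\C)C(=O)O | starting material
28 | (E)-2-methylbut-2-en-1-ol | C/C=C(\C)CO | intermediate
29 | [(2R,3R)-2,3-dimethyloxiran-2-yl]methanol | OC[C@@]1(C)O[C@@H]1C | intermediate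
30 | (2S,3R)-2,3-dimethyloxirane-2-carbaldehyde (not isolated) | O=C[C@@]1(C)O[C@@H]1C | intermediate
31 | (2S,3R)-2,3-dimethyloxirane-2-carboxylic acid | OC(=O)[C@@]1(C)O[C@@H]1C | intermediate
32 | (2S,3R)-2,3-dimethyloxirane-2-carboxylic 2,4,6-trichlorobenzoic anhydride (not isolated) | O=C(OC(=O)[C@@]1(C)O[C@@H]1C)c1c(Cl)cc(Cl)cc1Cl | intermediate
33 | 9-O-triethylsilyl ether of the target | C=C1C(=O)O[C@@H]2/C=C(\C)CC/C=C(/C)[C@@H](O[Si](CC)(CC)CC)[C@@H](OC(=O)[C@@]3(C)O[C@@H]3C)[C@@]12O | intermediate
34 | CNP0420662.1: (1(10)Z,4E,6R,7R,8R,9R)-7,9-dihydroxy-8-{[(2S,3R)-2,3-dimethyloxirane-2-carbonyl]oxy}germacra-1(10),4,11(13)-trien-6,12-olide | C=C1C(=O)O[C@@H]2/C=C(\C)CC/C=C(/C)[C@@H](O)[C@@H](OC(=O)[C@@]3(C)O[C@@H]3C)[C@@]12O | target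

**Step count and risks**

Total step count: 22. Longest linear sequence: 16 steps (steps 1–4, 7, 9–17, 21, 22).

Steps most likely to fail:

1. Step 13 (the new method). Ring closure may lose to alkyne oligomerisation or to direct methyl transfer to the aldehyde, the coupling may take the exo regiochemistry, and the facial selectivity at C6 rests on a model without direct precedent. Fallback with known chemistry: setting out from 17, Negishi carboalumination (AlMe3, Cp2ZrCl2, CH2Cl2) followed by iodinolysis gives the E-vinyl iodide F1. Swern oxidation of its primary TES ether as in step 12 gives the iodo aldehyde F2. An intramolecular Nozaki–Hiyama–Kishi reaction (CrCl2, catalytic NiCl2, DMSO/THF, high dilution) then forms the same C5–C6 bond and comes back to the route at 20.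

2. Step 10. Magnesium chelation by the dioxolane oxygen may not outweigh the non-chelated Felkin–Anh pathway, which would give poor or inverted facial selectivity at C7, and conjugate addition to the enone may compete. Fallback: the order in which C6 and C11 are attached to C7 is reversed, so that the non-chelated pathway gives the required epimer. Setting out from 10, [(4-methoxybenzyl)oxy]methyllithium F3 (from the corresponding tributylstannane and n-BuLi, THF, −78 °C) acylates to the α-PMB-oxy ketone F4. Addition of 13 in Et2O at −78 °C (Felkin–Anh, O8 anti to the nucleophile) gives the tertiary alcohol F5. DDQ in wet CH2Cl2 removes the PMB group to give the TMS-alkynyl diol F6, and K2CO3/MeOH comes back to the route at 16.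

3. Step 17. Site selectivity between O9 and O8 may be poor, or both may be silylated. Fallback: a bridging group replaces the steric mono-silylation. Setting out from 25, t-Bu2Si(OTf)2 with 2,6-lutidine ties the 1,3-related O7 and O9 into the six-membered 7,9-O-di-tert-butylsilylene F7 and leaves O8 free. Yamaguchi esterification with 31 as in step 21 gives the silylene ester F8, and HF·pyridine removes the silylene and comes back to the route at 34.

**Further compounds**

F1 | step 13 | E-vinyl iodide (5-iodo, C15 methyl on C4 cis to iodine; otherwise as 17) | I/C=C(\C)CC/C=C(/C)[C@@H](OC1(C)C)[C@@H](O1)[C@](O[Si](CC)(CC)CC)(CO[Si](CC)(CC)CC)C(=C)CO[Si](C)(C)C(C)(C)C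
F2 | step 13 | iodo aldehyde (C6 aldehyde of F1) | I/C=C(\C)CC/C=C(/C)[C@@H](OC1(C)C)[C@@H](O1)[C@](O[Si](CC)(CC)CC)(C=O)C(=C)CO[Si](C)(C)C(C)(C)C
F3 | step 10 | [(4-methoxybenzyl)oxy]methyllithium | [Li]COCc1ccc(OC)cc1
F4 | step 10 | α-PMB-oxy ketone (C7 ketone carrying C6H2OPMB) | C[Si](C)(C)C#CCC/C=C(/C)[C@@H](OC1(C)C)[C@@H](O1)C(=O)COCc1ccc(OC)cc1
F5 | step 10 | tertiary alcohol (C7–OH, C6–OPMB, C7 as in 16) | C[Si](C)(C)C#CCC/C=C(/C)[C@@H](OC1(C)C)[C@@H](O1)[C@](O)(COCc1ccc(OC)cc1)C(=C)CO[Si](C)(C)C(C)(C)C
F6 | step 10 | TMS-alkynyl diol (16 with the alkynyl TMS group still in place) | C[Si](C)(C)C#CCC/C=C(/C)[C@@H](OC1(C)C)[C@@H](O1)[C@](O)(CO)C(=C)CO[Si](C)(C)C(C)(C)C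
F7 | step 17 | 7,9-O-di-tert-butylsilylene of 25 | C=C1C(=O)O[C@@H]2/C=C(\C)CC/C=C(/C)[C@@H](O[Si]3(C(C)(C)C)C(C)(C)C)[C@@H](O)[C@@]12O3
F8 | step 17 | silylene ester (8-O-epoxy ester of F7) | C=C1C(=O)O[C@@H]2/C=C(\C)CC/C=C(/C)[C@@H](O[Si]3(C(C)(C)C)C(C)(C)C)[C@@H](OC(=O)[C@@]4(C)O[C@@H]4C)[C@@]12O3
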